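**Retrosynthetic overview**

1. Target ⇒ linoleic acid + the (S)-diol carrying the 6-prenylindole; the last step esterifies only the primary OH, leaving the tertiary OH and indole N–H free.
2. Prenyl diol ⇒ 6-bromo diol + prenylstannane (Stille). The prenyl group enters only after the carbene step, because a trisubstituted alkene would itself react with a rhodium carbene.
3. 6-Bromo diol ⇒ N-Boc, O-TMS protected β-silyloxy trichloroethyl ester (ester reduction, then loss of Boc and TMS).
4. Key disconnection: the bond between the stereocenter and the carbinol carbon, and the only stereocenter, come from a new enantioselective insertion of an (indol-3-yl)carbene into the tertiary O–C–H bond of isopropoxytrimethylsilane (an acetone-aldol equivalent). The diazo ester comes from 6-bromoindole-3-acetic acid.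
5. No ring is formed in the route: the indole (both rings) is bought intact.

Assumption 1: 2-(6-bromo-1H-indol-3-yl)acetic acid is bought as a catalogue compound.
Assumption 2: Rh2(TCPTAD)4 is defined as the enantiomer that gives the (2R) ester 7 in step 4, as judged by the measured sense of induction.

**Route**

Step 1
Reactants: 1 2-(6-bromo-1H-indol-3-yl)acetic acid; 2 trichloroethanol (2,2,2-trichloroethan-1-ol)
Product: 3 2,2,2-trichloroethyl 2-(6-bromo-1H-indol-3-yl)acetate
Conditions: N,N'-dicyclohexylcarbodiimide, DMAP (cat.), CH2Cl2, 0 °C → rt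
Reagents that add atoms: none
Why: Steglich esterification of the arylacetic acid, in which the weakly nucleophilic indole N–H does not compete; the trichloroethyl ester is chosen because it gives the best site- and enantioselectivity with bulky dirhodium carboxylate catalysts later on.

Step 2
Reactants: 3 2,2,2-trichloroethyl 2-(6-bromo-1H-indol-3-yl)acetate
Product: 4 tert-butyl 6-bromo-3-[2-oxo-2-(2,2,2-trichloroethoxy)ethyl]-1H-indole-1-carboxylate
Conditions: Boc2O, DMAP (cat.), MeCN, rt
Reagents that add atoms: di-tert-butyl dicarbonate (Boc2O), CC(C)(C)OC(=O)OC(=O)OC(C)(C)C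
Why: DMAP-catalysed N-carbamoylation of the indole, which blocks N–H insertion and deactivates the C2=C3 bond toward the carbene of step 4.

Step 3
Reactants: 4 tert-butyl 6-bromo-3-[2-oxo-2-(2,2,2-trichloroethoxy)ethyl]-1H-indole-1-carboxylate
Product: 5 tert-butyl 6-bromo-3-[1-diazo-2-oxo-2-(2,2,2-trichloroethoxy)ethyl]-1H-indole-1-carboxylate
Conditions: p-ABSA, DBU, MeCN, 0 °C → rt
Reagents that add atoms: 4-acetamidobenzenesulfonyl azide (p-ABSA), CC(=O)Nc1ccc(cc1)S(=O)(=O)N=[N+]=[N-]
Why: Regitz diazo transfer to the methylene group activated by both the heteroaryl ring and the ester, the standard entry to donor/acceptor diazoacetates.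

Step 4
Reactants: 5 tert-butyl 6-bromo-3-[1-diazo-2-oxo-2-(2,2,2-trichloroethoxy)ethyl]-1H-indole-1-carboxylate; 6 isopropoxytrimethylsilane
Product: 7 2,2,2-trichloroethyl (2R)-2-[6-bromo-1-(tert-butoxycarbonyl)-1H-indol-3-yl]-3-methyl-3-[(trimethylsilyl)oxy]butanoate
Conditions: Rh2(TCPTAD)4 {dirhodium tetrakis[(1-adamantyl)(tetrachlorophthalimido)acetate]} (1 mol %, whichever enantiomer leads to 7), 6 (5 equiv), 4 Å molecular sieves, CH2Cl2, 40 °C, slow addition of 5 over 3 h
Reagents that add atoms: none
Why: Proposed new method: enantioselective intermolecular insertion of a dirhodium-bound (indol-3-yl)(ester) donor/acceptor carbene into the tertiary α-oxy C–H bond of an isopropyl silyl ether, a catalytic asymmetric acetone-aldol equivalent; the diazo ester loses N2 at the divalent rhodium centre to give an electrophilic carbene that reacts through a concerted, asynchronous three-centre hydride-transfer/C–C bond-forming transition state in which positive charge builds on the C–H carbon, here stabilised by the oxygen lone pair and two methyl groups, so this bond far outpaces the primary C–H bonds of the CH3 and SiCH3 groups, while the weakly basic, hindered silyl ether oxygen disfavours oxonium ylide formation; the bowl-shaped chiral ligand wall admits the C–H bond to one face of the carbene only, which sets the (2R) stereocenter directly; the closest known reaction types are dirhodium-catalysed donor/acceptor-carbene insertion into secondary C–H bonds α to oxygen of silyl ethers and tetraalkoxysilanes, and tertiary-selective C–H insertion of trichloroethyl aryldiazoacetates with this same catalyst.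

Step 5
Reactants: 7 2,2,2-trichloroethyl (2R)-2-[6-bromo-1-(tert-butoxycarbonyl)-1H-indol-3-yl]-3-methyl-3-[(trimethylsilyl)oxy]butanoate
Product: 8 tert-butyl 6-bromo-3-[(2S)-1-hydroxy-3-methyl-3-[(trimethylsilyl)oxy]butan-2-yl]-1H-indole-1-carboxylate
Conditions: i-Bu2AlH (DIBAL-H, 3 equiv), CH2Cl2, −78 → −20 °C; aq. KNaC4H4O6 work-up
Reagents that add atoms: none
Why: Hydride reduction of the activated trichloroethyl ester to the primary alcohol under non-basic, low-temperature conditions, so the α-aryl stereocenter is not epimerised and silanolate is not eliminated (the descriptor changes from R to S only because CH2OH now ranks below the carbinol carbon); any partial loss of Boc is harmless because step 6 removes it.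

Step 6
Reactants: 8 tert-butyl 6-bromo-3-[(2S)-1-hydroxy-3-methyl-3-[(trimethylsilyl)oxy]butan-2-yl]-1H-indole-1-carboxylate
Product: 9 (2S)-2-(6-bromo-1H-indol-3-yl)-3-methylbutane-1,3-diol
Conditions: K2CO3 (0.5 equiv), MeOH, 40 °C
Reagents that add atoms: none
Why: Base-catalysed methanolysis cleaves the indole carbamate (indolide is a good leaving group) and the trimethylsilyl ether in one operation without touching the stereocenter, and the diol offers a chance to raise the ee by recrystallisation.

Step 7
Reactants: 9 (2S)-2-(6-bromo-1H-indol-3-yl)-3-methylbutane-1,3-diol; 10 tributyl(3-methylbut-2-en-1-yl)stannane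
Product: 11 (2S)-3-methyl-2-[6-(3-methylbut-2-en-1-yl)-1H-indol-3-yl]butane-1,3-diol
Conditions: 10 (1.5 equiv), Pd(PPh3)4 (5 mol %), DMF, 100 °C, Ar
Reagents that add atoms: none
Why: Stille cross-coupling at the aryl bromide under zerovalent palladium catalysis tolerates free N–H and O–H groups, and the aryl(prenyl)palladium intermediate reductively eliminates at the unsubstituted allyl terminus to give the linear prenyl arene.

Step 8
Reactants: 11 (2S)-3-methyl-2-[6-(3-methylbut-2-en-1-yl)-1H-indol-3-yl]butane-1,3-diol; 12 linoleic acid [(9Z,12Z)-octadeca-9,12-dienoic acid]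
Product: 13 (2S)-3-hydroxy-3-methyl-2-[6-(3-methylbut-2-en-1-yl)-1H-indol-3-yl]butyl (9Z,12Z)-octadeca-9,12-dienoate (CNP0180241.1)
Conditions: 12 (1.1 equiv), N,N'-diisopropylcarbodiimide (1.2 equiv), DMAP (0.1 equiv), CH2Cl2, 0 °C → rt, Ar, dark
Reagents that add atoms: none
Why: Steglich esterification acylates the primary alcohol selectively over the tertiary alcohol and the electron-rich indole N–H, under conditions mild enough to keep the skipped Z,Z-diene, the prenyl group and the stereocenter intact.

**Compound list**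

1 | 2-(6-bromo-1H-indol-3-yl)acetic acid | OC(=O)Cc1c[nH]c2cc(Br)ccc12 | starting material
2 | 2,2,2-trichloroethanol | OCC(Cl)(Cl)Cl | starting material
3 | 2,2,2-trichloroethyl 2-(6-bromo-1H-indol-3-yl)acetate | ClC(Cl)(Cl)COC(=O)Cc1c[nH]c2cc(Br)ccc12 | intermediate
4 | tert-butyl 6-bromo-3-[2-oxo-2-(2,2,2-trichloroethoxy)ethyl]-1H-indole-1-carboxylate | ClC(Cl)(Cl)COC(=O)Cc1cn(C(=O)OC(C)(C)C)c2cc(Br)ccc12 | intermediate
5 | tert-butyl 6-bromo-3-[1-diazo-2-oxo-2-(2,2,2-trichloroethoxy)ethyl]-1H-indole-1-carboxylate | ClC(Cl)(Cl)COC(=O)C(=[N+]=[N-])c1cn(C(=O)OC(C)(C)C)c2cc(Br)ccc12 | intermediate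
6 | isopropoxytrimethylsilane | CC(C)O[Si](C)(C)C | starting material
7 | 2,2,2-trichloroethyl (2R)-2-[6-bromo-1-(tert-butoxycarbonyl)-1H-indol-3-yl]-3-methyl-3-[(trimethylsilyl)oxy]butanoate | ClC(Cl)(Cl)COC(=O)[C@H](c1cn(C(=O)OC(C)(C)C)c2cc(Br)ccc12)C(C)(C)O[Si](C)(C)C | intermediate
8 | tert-butyl 6-bromo-3-[(2S)-1-hydroxy-3-methyl-3-[(trimethylsilyl)oxy]butan-2-yl]-1H-indole-1-carboxylate | OC[C@H](c1cn(C(=O)OC(C)(C)C)c2cc(Br)ccc12)C(C)(C)O[Si](C)(C)C | intermediate
9 | (2S)-2-(6-bromo-1H-indol-3-yl)-3-methylbutane-1,3-diol | OC[C@H](c1c[nH]c2cc(Br)ccc12)C(C)(C)O | intermediate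
10 | tributyl(3-methylbut-2-en-1-yl)stannane | CCCC[Sn](CCCC)(CCCC)CC=C(C)C | starting material
11 | (2S)-3-methyl-2-[6-(3-methylbut-2-en-1-yl)-1H-indol-3-yl]butane-1,3-diol | OC[C@H](c1c[nH]c2cc(CC=C(C)C)ccc12)C(C)(C)O | intermediate
12 | linoleic acid, (9Z,12Z)-octadeca-9,12-dienoic acid | CCCCC/C=C\C/C=C\CCCCCCCC(O)=O | starting material
13 | (2S)-3-hydroxy-3-methyl-2-[6-(3-methylbut-2-en-1-yl)-1H-indol-3-yl]butyl (9Z,12Z)-octadeca-9,12-dienoate | CCCCC/C=C\C/C=C\CCCCCCCC(=O)OC[C@H](c1c[nH]c2cc(CC=C(C)C)ccc12)C(C)(C)O | target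

**Step count and risk**

Total step count: 8. Longest linear sequence: 8 steps (1 → 13).

Three steps most likely to fail:

Step 4 (the proposed new method). Risks are slow insertion at the congested tertiary site, carbene dimerisation and a modest ee. The fallback uses known auxiliary-controlled titanium enolate aldol chemistry; it sets out from 4 and comes back to the route at 9. The trichloroethyl ester of 4 is cleaved with Zn dust in AcOH/THF to give [6-bromo-1-(tert-butoxycarbonyl)-1H-indol-3-yl]acetic acid F1. Pivaloyl chloride and Et3N in THF at −20 °C convert it into the mixed pivalic anhydride F2, which without isolation acylates one enantiomer of 4-benzyl-1,3-oxazolidin-2-one (LiCl, Et3N) to give 4-benzyl-3-{[6-bromo-1-(tert-butoxycarbonyl)-1H-indol-3-yl]acetyl}-1,3-oxazolidin-2-one F3. Soft enolisation with TiCl4 and i-Pr2NEt in CH2Cl2 at −78 °C followed by acetone gives the tertiary aldol 4-benzyl-3-{(2R)-2-[6-bromo-1-(tert-butoxycarbonyl)-1H-indol-3-yl]-3-hydroxy-3-methylbutanoyl}-1,3-oxazolidin-2-one F4; the hand of the Evans auxiliary is chosen so that the facial sense of the chlorotitanium enolate leads to the (2R) centre. LiBH4 in THF/MeOH at 0 °C removes the auxiliary reductively to give tert-butyl 6-bromo-3-[(2S)-1,3-dihydroxy-3-methylbutan-2-yl]-1H-indole-1-carboxylate F5, and K2CO3 in MeOH as in step 6 gives 9.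

Step 7. Risks are formation of the branched (1,1-dimethylallyl) isomer and protodestannylation. The fallback builds the prenyl group in two stages; it sets out from 9 and comes back at 11. Stille coupling of 9 with allyltributylstannane (Pd(PPh3)4, DMF, 90 °C), where no regiochemical question arises, gives (2S)-3-methyl-2-[6-(prop-2-en-1-yl)-1H-indol-3-yl]butane-1,3-diol F6. Cross-metathesis of F6 with excess 2-methylbut-2-ene using the second-generation Grubbs catalyst RuCl2(=CHPh)(H2IMes)(PCy3) in CH2Cl2 at 40 °C gives 11.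

Step 5. Risks are sluggish reduction of the congested ester, epimerisation at the aldehyde stage and side reactions at the CCl3 group. The fallback unmasks the acid first; it sets out from 7 and comes back at 8. Zn dust in THF/aq. KH2PO4 at rt removes the trichloroethyl group reductively to give (2R)-2-[6-bromo-1-(tert-butoxycarbonyl)-1H-indol-3-yl]-3-methyl-3-[(trimethylsilyl)oxy]butanoic acid F7. BH3·SMe2 in THF (0 °C → rt) then reduces the carboxylic acid chemoselectively, leaving carbamate, silyl ether and aryl bromide untouched, to give 8.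

**Further compounds**

F1 | step 4 | [6-bromo-1-(tert-butoxycarbonyl)-1H-indol-3-yl]acetic acid | OC(=O)Cc1cn(C(=O)OC(C)(C)C)c2cc(Br)ccc12
F2 | step 4 | [6-bromo-1-(tert-butoxycarbonyl)-1H-indol-3-yl]acetic pivalic anhydride | CC(C)(C)C(=O)OC(=O)Cc1cn(C(=O)OC(C)(C)C)c2cc(Br)ccc12
F3 | step 4 | 4-benzyl-3-{[6-bromo-1-(tert-butoxycarbonyl)-1H-indol-3-yl]acetyl}-1,3-oxazolidin-2-one (hand of the auxiliary not drawn here or in F4) | O=C(Cc1cn(C(=O)OC(C)(C)C)c2cc(Br)ccc12)N1C(Cc2ccccc2)COC1=O
F4 | step 4 | 4-benzyl-3-{(2R)-2-[6-bromo-1-(tert-butoxycarbonyl)-1H-indol-3-yl]-3-hydroxy-3-methylbutanoyl}-1,3-oxazolidin-2-one | O=C([C@H](c1cn(C(=O)OC(C)(C)C)c2cc(Br)ccc12)C(C)(C)O)N1C(Cc2ccccc2)COC1=O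
F5 | step 4 | tert-butyl 6-bromo-3-[(2S)-1,3-dihydroxy-3-methylbutan-2-yl]-1H-indole-1-carboxylate | OC[C@H](c1cn(C(=O)OC(C)(C)C)c2cc(Br)ccc12)C(C)(C)O
F6 | step 7 | (2S)-3-methyl-2-[6-(prop-2-en-1-yl)-1H-indol-3-yl]butane-1,3-diol | OC[C@H](c1c[nH]c2cc(CC=C)ccc12)C(C)(C)O
F7 | step 5 | (2R)-2-[6-bromo-1-(tert-butoxycarbonyl)-1H-indol-3-yl]-3-methyl-3-[(trimethylsilyl)oxy]butanoic acid | OC(=O)[C@H](c1cn(C(=O)OC(C)(C)C)c2cc(Br)ccc12)C(C)(C)O[Si](C)(C)C
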